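The seven-membered carbocycle is not closed directly. Because the hydroxyl-bearing C7 lies four bonds from C1′ of the syringyl ring, oxidation of the open-chain phenol first closes a six-membered 1-oxaspiro ring (O7, C7, C8, C8′, C7′, C1′). In the key step the C1′–O bond of this doubly vinylogous ketal ionises and the 3′,5′-dimethoxy-stabilised aryloxenium ion is captured by C2 of ring A (ortho to C1, para to the 5-methoxy group). The tetrahydropyran thereby grows by one atom into the benzo-fused seven-membered ring, C1′ becomes the all-carbon spiro centre and O7 returns as the free C7 alcohol. The precursor is a spiro quinol ether with no bond between the two carbocycles.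

Key step: step 9

Atom labels (lignan numbering): ring A = trimethoxybenzene ring, C1 bears C7 and C2 bears the spiro carbon; C7 = CH(OH), C8 and C8′ = CHMe, C7′ = CH2; ring B = dienone ring with C1′ spiro, C3′/C5′ methoxylated and C4′ the carbonyl carbon.

Remark: lactone 3 and the THF solution of Grignard reagent 11 are taken as catalogue compounds; C1′ is not a stereocentre (two identical dienone arms), so only C7, C8 and C8′ need control.

Step 1
Reactants: 1 4-bromo-2,6-dimethoxyphenol
Product: 2 (4-bromo-2,6-dimethoxyphenoxy)(tert-butyl)dimethylsilane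
Conditions: TBSCl, imidazole, DMF, 23 °C
Reagents that add atoms: tert-butyldimethylsilyl chloride CC(C)(C)[Si](C)(C)Cl
Why: Silyl ether formation masks the acidic phenol so that it does not quench the organozinc, hydride and Grignard reagents used later, and fluoride removes it again under mild conditions.

Step 2
Reactants: 3 (S)-4-methyldihydrofuran-2(3H)-one
Product: 5 (3S,4S)-3,4-dimethyldihydrofuran-2(3H)-one, via lithium enolate 4 (not isolated)
Conditions: LiN(iPr)2, THF, −78 °C; MeI, −78 → −40 °C
Reagents that add atoms: iodomethane CI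
Why: Lactone enolate alkylation, in which the lithium enolate is methylated on the face opposite the C4 methyl group, so the new centre (C8 of the target) is set trans to C8′ under substrate control.

Step 3
Reactants: 5 (3S,4S)-3,4-dimethyldihydrofuran-2(3H)-one
Product: 7 methyl (2S,3S)-4-iodo-2,3-dimethylbutanoate, via trimethylsilyl ester 6 (not isolated)
Conditions: Me3SiI, CH2Cl2, 40 °C; then MeOH, 23 °C
Reagents that add atoms: iodotrimethylsilane C[Si](C)(C)I; methanol CO
Why: Iodotrimethylsilane lactone cleavage, in which silylation of the carbonyl oxygen lets iodide open the ring by SN2 attack at the primary O–CH2 carbon (no stereocentre is touched) and methanol converts the silyl ester into the methyl ester.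

Step 4
Reactants: 7 methyl (2S,3S)-4-iodo-2,3-dimethylbutanoate; 2 (4-bromo-2,6-dimethoxyphenoxy)(tert-butyl)dimethylsilane
Product: 9 methyl (2S,3R)-4-[4-(tert-butyldimethylsilyloxy)-3,5-dimethoxyphenyl]-2,3-dimethylbutanoate, via alkylzinc iodide 8 (not isolated)
Conditions: Zn dust, LiCl, THF, 40 °C; then 2, Pd(OAc)2 (2 mol %), SPhos (4 mol %), THF, 40 °C
Reagents that add atoms: none
Why: Zinc insertion followed by Negishi cross-coupling, in which the ester-tolerant primary alkylzinc iodide is coupled with the electron-rich aryl bromide by a Pd/SPhos catalyst that eliminates reductively faster than it β-eliminates, forming the C7′–C1′ bond without touching C8 or C8′.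

Step 5
Reactants: 9 methyl (2S,3R)-4-[4-(tert-butyldimethylsilyloxy)-3,5-dimethoxyphenyl]-2,3-dimethylbutanoate
Product: 10 (2S,3R)-4-[4-(tert-butyldimethylsilyloxy)-3,5-dimethoxyphenyl]-2,3-dimethylbutanal
Conditions: iBu2AlH (1.1 equiv), CH2Cl2, −78 °C; then H2O, KNaC4H4O6 work-up
Reagents that add atoms: none
Why: Partial ester reduction with iBu2AlH, in which the tetrahedral aluminium hemiacetal is stable at −78 °C and releases the aldehyde only on work-up, so over-reduction and epimerisation at the α-carbon should be avoided.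

Step 6
Reactants: 10 (2S,3R)-4-[4-(tert-butyldimethylsilyloxy)-3,5-dimethoxyphenyl]-2,3-dimethylbutanal; 11 3,4,5-trimethoxyphenylmagnesium bromide
Product: 12 (1R,2S,3R)-4-[4-(tert-butyldimethylsilyloxy)-3,5-dimethoxyphenyl]-2,3-dimethyl-1-(3,4,5-trimethoxyphenyl)butan-1-ol
Conditions: THF, −78 °C; then H2O
Reagents that add atoms: none
Why: Felkin–Anh-controlled Grignard addition, in which the aryl nucleophile attacks the aldehyde anti to the branched C8′ substituent on C8 with the C8 hydrogen next to its path, which should give the 7,8-syn alcohol, that is (7R), as the major diastereomer, separable from its C7 epimer by chromatography.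

Step 7
Reactants: 12 (1R,2S,3R)-4-[4-(tert-butyldimethylsilyloxy)-3,5-dimethoxyphenyl]-2,3-dimethyl-1-(3,4,5-trimethoxyphenyl)butan-1-ol
Product: 13 4-[(2R,3S,4R)-4-hydroxy-2,3-dimethyl-4-(3,4,5-trimethoxyphenyl)butyl]-2,6-dimethoxyphenol
Conditions: Bu4NF, AcOH, THF, 0 °C
Reagents that add atoms: none
Why: Fluoride-induced cleavage of the aryl silyl ether, buffered with AcOH so that the phenoxide is protonated at once, leaves the benzylic alcohol and all three stereocentres unaffected.

Step 8
Reactants: 13 4-[(2R,3S,4R)-4-hydroxy-2,3-dimethyl-4-(3,4,5-trimethoxyphenyl)butyl]-2,6-dimethoxyphenol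
Product: 14 (2R,3S,4R)-8,10-dimethoxy-3,4-dimethyl-2-(3,4,5-trimethoxyphenyl)-1-oxaspiro[5.5]undeca-7,10-dien-9-one
Conditions: PhI(OAc)2 (1.05 equiv), MeCN, 0 °C, high dilution
Reagents that add atoms: none
Why: Hypervalent-iodine phenol dearomatisation (oxidative spiroetherification), in which ligand exchange of the phenol at trivalent iodine and loss of PhI give the aryloxenium ion, whose para carbon C1′ should be captured by the C7 hydroxyl through a six-membered transition state faster than by the arene in a non-fluorinated solvent, and no stereocentre is created because C1′ carries two identical ring arms.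

Step 9
Reactants: 14 (2R,3S,4R)-8,10-dimethoxy-3,4-dimethyl-2-(3,4,5-trimethoxyphenyl)-1-oxaspiro[5.5]undeca-7,10-dien-9-one
Product: 16 (7R,8S,9R)-9-hydroxy-2,3,3′,4,5′-pentamethoxy-7,8-dimethyl-6,7,8,9-tetrahydrospiro[benzo[7]annulene-5,1′-cyclohexa[2,5]dien]-4′-one (CNP0288561.1), via trimethylsilyl ether 15 (not isolated)
Conditions: Me3SiOTf (1.2 equiv), 2,6-di-tert-butyl-4-methylpyridine (1.5 equiv), CH2Cl2, −78 °C; then K2CO3, MeOH, 0 °C
Reagents that add atoms: none
Why: Proposed new method: Me3SiOTf silylates the ring oxygen, and the C1′–O bond, the ketal-type bond of a doubly vinylogous ketal (C1′–C2′=C3′–OMe and C1′–C6′=C5′–OMe), ionises to the 2,6-dimethoxy-4-alkylaryloxenium ion while O7 leaves as its silyl ether; C2 of ring A then attacks C1′ and the hindered pyridine removes the proton, so the six-membered oxacycle becomes the seven-membered carbocycle by a formal 1,3-shift of C1′ from O7 to C2. The closest known reaction types are the Ferrier-type substitution of vinylogous acetals by electron-rich arenes, the O-to-C rearrangement of aryl glycosides and the acid-induced cyclisation of p-quinol acetates onto tethered arenes. The ring closes by a 7-endo-trig Friedel–Crafts attack of the arene bond C1=C2 on the cationic spiro carbon. No new stereocentre is formed, because C1′ carries two identical dienone arms, and C7, C8 and C8′ keep their configuration because only the C1′–O bond is broken. The step needs attack at C1′ and not at C2′ (eight-membered biaryl), ionisation of C1′–O and not of the benzylic C7–O bond, and no aryl migration in the product; the charge of the oxenium ion lies on C1′, C3′ and C5′ and not on C2′, C1′–O cleavage is driven on by irreversible C–C bond formation while benzylic ionisation can only re-close, and the proton-free medium at −78 °C with O7 capped as its silyl ether gives the dienone–phenol path no Brønsted acid.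

Compound list
1 | 4-bromo-2,6-dimethoxyphenol | Oc1c(OC)cc(Br)cc1OC | starting material
2 | (4-bromo-2,6-dimethoxyphenoxy)(tert-butyl)dimethylsilane | CC(C)(C)[Si](C)(C)Oc1c(OC)cc(Br)cc1OC | intermediate
3 | (S)-4-methyldihydrofuran-2(3H)-one | O=C1C[C@H](C)CO1 | starting material
4 | lithium (S)-4-methyl-4,5-dihydrofuran-2-olate (lithium enolate of 3) | [Li]OC1=C[C@H](C)CO1 | intermediate
5 | (3S,4S)-3,4-dimethyldihydrofuran-2(3H)-one (trans) | O=C1[C@@H](C)[C@H](C)CO1 | intermediate
6 | trimethylsilyl (2S,3S)-4-iodo-2,3-dimethylbutanoate | IC[C@@H](C)[C@H](C)C(=O)O[Si](C)(C)C | intermediate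
7 | methyl (2S,3S)-4-iodo-2,3-dimethylbutanoate | IC[C@@H](C)[C@H](C)C(=O)OC | intermediate
8 | iodo[(2S,3S)-4-methoxy-2,3-dimethyl-4-oxobutyl]zinc | I[Zn]C[C@@H](C)[C@H](C)C(=O)OC | intermediate
9 | methyl (2S,3R)-4-[4-(tert-butyldimethylsilyloxy)-3,5-dimethoxyphenyl]-2,3-dimethylbutanoate | CC(C)(C)[Si](C)(C)Oc1c(OC)cc(C[C@@H](C)[C@H](C)C(=O)OC)cc1OC | intermediate
10 | (2S,3R)-4-[4-(tert-butyldimethylsilyloxy)-3,5-dimethoxyphenyl]-2,3-dimethylbutanal | CC(C)(C)[Si](C)(C)Oc1c(OC)cc(C[C@@H](C)[C@H](C)C=O)cc1OC | intermediate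
11 | 3,4,5-trimethoxyphenylmagnesium bromide | COc1cc([Mg]Br)cc(OC)c1OC | starting material
12 | (1R,2S,3R)-4-[4-(tert-butyldimethylsilyloxy)-3,5-dimethoxyphenyl]-2,3-dimethyl-1-(3,4,5-trimethoxyphenyl)butan-1-ol | CC(C)(C)[Si](C)(C)Oc1c(OC)cc(C[C@@H](C)[C@H](C)[C@@H](O)c2cc(OC)c(OC)c(OC)c2)cc1OC | intermediate
13 | 4-[(2R,3S,4R)-4-hydroxy-2,3-dimethyl-4-(3,4,5-trimethoxyphenyl)butyl]-2,6-dimethoxyphenol | Oc1c(OC)cc(C[C@@H](C)[C@H](C)[C@@H](O)c2cc(OC)c(OC)c(OC)c2)cc1OC | intermediate
14 | (2R,3S,4R)-8,10-dimethoxy-3,4-dimethyl-2-(3,4,5-trimethoxyphenyl)-1-oxaspiro[5.5]undeca-7,10-dien-9-one | COC1=CC2(C=C(OC)C1=O)C[C@@H](C)[C@H](C)[C@@H](O2)c1cc(OC)c(OC)c(OC)c1 | intermediate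
15 | (7R,8S,9R)-2,3,3′,4,5′-pentamethoxy-7,8-dimethyl-9-(trimethylsilyloxy)-6,7,8,9-tetrahydrospiro[benzo[7]annulene-5,1′-cyclohexa[2,5]dien]-4′-one | COC1=CC2(C=C(OC)C1=O)C[C@@H](C)[C@H](C)[C@@H](O[Si](C)(C)C)c1cc(OC)c(OC)c(OC)c12 | intermediate
16 | (7R,8S,9R)-9-hydroxy-2,3,3′,4,5′-pentamethoxy-7,8-dimethyl-6,7,8,9-tetrahydrospiro[benzo[7]annulene-5,1′-cyclohexa[2,5]dien]-4′-one (CNP0288561.1) | COC1=CC2(C=C(OC)C1=O)C[C@@H](C)[C@H](C)[C@@H](O)c1cc(OC)c(OC)c(OC)c12 | target

Total step count: 9 steps. Longest linear sequence: 8 steps (steps 2 to 9, from lactone 3 to target 16); step 1 is a one-step side branch.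

Steps most likely to fail

1. Step 9 (proposed new method). Ionisation may take place at the benzylic C7–O bond instead of C1′–O, with epimerisation at C7 or elimination towards C7=C8. The silylated dienone may also suffer an alkyl shift, or the product may go on to the dibenzocyclooctadiene by aryl migration. The fallback uses known chemistry, the direct phenol–arene coupling with a hypervalent iodine reagent, which closes the seven-membered ring in one bond-forming step. It sets out from alcohol 12: acetylation (Ac2O, pyridine, DMAP) gives silyl ether acetate F1, and Bu4NF/AcOH frees phenol acetate F2. PhI(OCOCF3)2 in CF3CH2OH at −40 °C then couples C1′ with C2 to spirodienone acetate F3, and K2CO3 in MeOH removes the acetate, so that the route is rejoined at target 16.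

2. Step 8. The aryloxenium intermediate may lose a C7′ proton to give the p-quinone methide, which O7 then traps at C7′ as a tetrahydrofuran. Acetate or the arene may also capture C1′ before O7 does, since the oxacycle has to form with an axial aryl group. The fallback sets out from phenol 13: oxidation with PhI(OAc)2 in MeOH gives quinol methyl ether F4 by solvent capture. Catalytic camphorsulfonic acid in CH2Cl2 over 5 Å molecular sieves then exchanges the C1′ methoxy group for O7 with loss of MeOH, returning to the route at spiro ether 14.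

3. Step 6. Facial selectivity in the addition to the α-methyl aldehyde may be poor, so that the C7 epimer forms in a large share. The fallback sets out from 12 as obtained (mixture of C7 epimers): Dess–Martin periodinane oxidises both epimers to aryl ketone F5. BH3·SMe2 with the Me-CBS oxazaborolidine (whichever enantiomer leads to the required C7 configuration) then delivers hydride under catalyst control and returns the (7R)-alcohol 12.

Further compounds
F1 | step 9 | (1R,2S,3R)-4-[4-(tert-butyldimethylsilyloxy)-3,5-dimethoxyphenyl]-2,3-dimethyl-1-(3,4,5-trimethoxyphenyl)butyl acetate | CC(C)(C)[Si](C)(C)Oc1c(OC)cc(C[C@@H](C)[C@H](C)[C@@H](OC(C)=O)c2cc(OC)c(OC)c(OC)c2)cc1OC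
F2 | step 9 | (1R,2S,3R)-4-(4-hydroxy-3,5-dimethoxyphenyl)-2,3-dimethyl-1-(3,4,5-trimethoxyphenyl)butyl acetate | Oc1c(OC)cc(C[C@@H](C)[C@H](C)[C@@H](OC(C)=O)c2cc(OC)c(OC)c(OC)c2)cc1OC
F3 | step 9 | (7R,8S,9R)-2,3,3′,4,5′-pentamethoxy-7,8-dimethyl-4′-oxo-6,7,8,9-tetrahydrospiro[benzo[7]annulene-5,1′-cyclohexa[2,5]dien]-9-yl acetate | COC1=CC2(C=C(OC)C1=O)C[C@@H](C)[C@H](C)[C@@H](OC(C)=O)c1cc(OC)c(OC)c(OC)c12
F4 | step 8 | 4-[(2R,3S,4R)-4-hydroxy-2,3-dimethyl-4-(3,4,5-trimethoxyphenyl)butyl]-2,4,6-trimethoxycyclohexa-2,5-dien-1-one | COC1=CC(OC)(C[C@@H](C)[C@H](C)[C@@H](O)c2cc(OC)c(OC)c(OC)c2)C=C(OC)C1=O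
F5 | step 6 | (2S,3R)-4-[4-(tert-butyldimethylsilyloxy)-3,5-dimethoxyphenyl]-2,3-dimethyl-1-(3,4,5-trimethoxyphenyl)butan-1-one | CC(C)(C)[Si](C)(C)Oc1c(OC)cc(C[C@@H](C)[C@H](C)C(=O)c2cc(OC)c(OC)c(OC)c2)cc1OC
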